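| flask | substrate | partner | free catalyst | product | time |
|---|---|---|---|---|---|
| south-west | 0.300 M | 0.360 M | 6.00 × 10⁻⁴ M |  |  |
| north-west | 0.120 M | 0.180 M | 6.00 × 10⁻⁴ M |  |  |
| north-east | 0.300 M | 0.360 M | 9.00 × 10⁻⁴ M |  |  |
| south-east | 0.300 M | 0.360 M | 6.00 × 10⁻⁴ M | 0.0900 M |  |
| west | 0.0600 M | 0.360 M | 6.00 × 10⁻⁴ M |  | 9.7 min |

| south-west run: time / min | south-west run: [substrate] / M | north-west run: time / min | north-west run: [substrate] / M | north-east run: time / min | north-east run: [substrate] / M | south-east run: time / min | south-east run: [substrate] / M |
|---|---|---|---|---|---|---|---|
| 0.39 | 0.2753 | 0.39 | 0.1085 | 0.39 | 0.2627 | 0.39 | 0.2729 |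
| 0.61 | 0.2593 | 0.61 | 0.1047 | 0.61 | 0.2399 | 0.61 | 0.2610 |
| 0.97 | 0.2455 | 0.97 | 0.0997 | 0.97 | 0.2209 | 0.97 | 0.2427 |
| 1.5 | 0.2184 | 1.5 | 0.0916 | 1.5 | 0.1867 | 1.5 | 0.2163 |
| 2.4 | 0.1889 | 2.4 | 0.0801 | 2.4 | 0.1500 | 2.4 | 0.1896 |
| 3.9 | 0.1562 | 3.9 | 0.0668 | 3.9 | 0.1139 | 3.9 | 0.1572 |
| 6.1 | 0.1299 | 6.1 | 0.0523 | 6.1 | 0.0830 | 6.1 | 0.1288 |
| 9.7 | 0.1047 | 9.7 | 0.0407 | 9.7 | 0.0609 | 9.7 | 0.1049 |

(standard deviation of a reading: 0.002 M)

- the exponent of [free catalyst] in the starting rate at the charge of the south-west run (at the point where two percent of the substrate have become product)
- the north-west run starts with 0.180 M less of substrate and of partner than the south-west run, and with no product. Compared where both hold the same amount of substrate, once fifteen percent of what the north-west run was charged with has turned into product, is the north-west run faster, slower or alike (within a tenth)?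
- substrate in the west run at 9.7 min, as a share of the substrate charged

- Overall: substrate + partner -> product, with free catalyst as catalyst.
- Constant volume, constant temperature.
- The analysis sees a species whether free or bound.
- "The second partner" is partner.
- An order is taken over about fifteen percent of the charge, up and down.

1. Start from what a turnover cannot change: partner minus substrate. Each turnover removes one of each, so in the south-west run the difference stays at 0.0600 M, and the north-west run has the same difference.

2. Let s and p be the shares of the substrate and partner charges still left. Write the rate as k times substrate times partner, and let k do what it likes in time. Then ln(p/s) divided by the difference is the time integral of k.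

3. Take the south-west run at 9.7 min: s is 0.349 and p is 0.458, which gives 4.51 M⁻¹. Call this the dose, the time integral of rate over substrate times partner. The north-west run at the same time gives 8.34 M⁻¹.

4. Give the west charge each dose in turn. Its difference is 0.300 M, so p stays at 0.833 or above, close to pseudo-first-order, and solving for s gives two answers. The south-west dose leaves 22.5%, and the north-west dose leaves 6.92%. The two ways part.

5. Find the cheat. The north-west run reads 0.1047 M at 0.61 min, and the south-west run reads 0.1047 M at 9.7 min, so substrate and partner match, while product differs. Yet the north-west run loses 0.0152 M min⁻¹ there, faster than the 0.00700 M min⁻¹ of the south-west run's last stretch. The south-east run, charged with 0.0900 M of product, reads 0.1049 M at 9.7 min, close to the south-west reading, so read k as fading with age.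

6. Compare late dose speed with early speed, split at 3.9 min. The ratio is 0.603 in the south-west run, lower than the 0.757 of the north-west run. The south-west run has the partner charge of the west run, and the north-west run has half of it, so I take the south-west dose, although the substrate charges differ too.

7. My own answers: the west run keeps 22.5% or somewhat more, and the north-west run is faster. Doses at 0.97 min in the north-east and south-west runs give an exponent of 1.15, a noisy reading.

8. The forecast says 1.1 (0.9 to 1.5), faster, and 8% (3% to 24%), lower than my west figure. Its ground: “I lean towards substrate saturation”.

The flask gives 28.8% for the west run, with exponent 1.0 and the north-west run faster. Fitted with main steps alone, the residual is 4.7 in units of the scatter.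

    free catalyst + substrate ⇌ catalyst-substrate complex, settled at all times (4.410 M⁻¹)
    catalyst-substrate complex + partner → product + free catalyst (1356 M⁻¹ min⁻¹)
    free catalyst + partner → spent catalyst + partner (2.796 M⁻¹ min⁻¹)
    2 partner ⇌ idle reagent dimer, settled at all times (4.250 M⁻¹)

That share means a west dose of 3.73 M⁻¹, less than the south-west dose. The north-east and south-west runs share one charge of substrate and partner, so half turned means the same dose in both, 2.57 M⁻¹. The north-east run reaches it at 2.40 min and the south-west run at 4.18 min, a mean dose speed 1.74 times as high.

The runs are simulated from invented constants; the scatter is artificial.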